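Target is a way station. starting material ⇌ other conformer (K1 = 0.75, k1 = 0.12 h⁻¹); starting material → target (k2 = 1.3 h⁻¹); other conformer → isomer of the product A (k3 = 3.1 h⁻¹); target ⇌ isomer of the product A (K4 = 3.9, k4 = 0.17 h⁻¹); target → over-reaction product (k5 = 0.046 h⁻¹); target ⇌ isomer of the product B (K6 = 0.71, k6 = 0.063 h⁻¹)

| setting | west | north | south |
|---|---|---|---|
| starting material | 2.5 M | 2.5 M | 2.5 M |
| time | 8.0 h |  | 8.0 h |
| remark | a tube with plug flow, the mixed feed as stated, residence time 8.0 h | a single well-mixed tank run continuously and read at steady state, 8.0 h in it on average | everything together in a closed stirred flask, run for 8.0 h |
1. the set-up with the highest amount of target at the outlet or at the end, in percent of the starting material put in ("none" if the first two lie within 2 percentage points) (west / north / south / none)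
2. amount of target at the outlet or at the end, in percent of the starting material put in, west
3. amount of target at the outlet or at the end, in percent of the starting material put in, north
4. amount of target at the outlet or at the end, in percent of the starting material put in, south
- the stated concentrations are those of everything mixed, before any reaction; amounts are the same in each set-up
- run time (west): 8.0 h

Starting material leaves with the summed constant kA = 1.42 h⁻¹, and the share s = 91.5 % of it goes straight to target. The remainder enters the other conformer, whose exit to isomer A is much faster than its way back. Target leaves with the summed forward constant D = 0.279 h⁻¹, smaller than kA. The quantity to carry is the drain number x = 2.23, D times the time spent in the vessel, a Damköhler number. At this x a well-mixed tank passes the fraction 0.309 of what it forms, and a tube or closed flask passes about 0.107.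

With no return, that gives 26.0 % for the north tank and 12.2 % for the west tube and south flask, which share one time course. The return from both isomers is the correction. In the north tank, their steady balances take the return number r = 0.561 off x, raising north to 31.5 %. Borrowing r for the exponent raises west and south to 21.4 %.

That borrowing is the weak link: r comes from the steady balances of a tank, and the isomers of a closed flask start at zero. Reforged, the return is read one drain time before the end, at 4.42 h. Reckoned with no return, isomer A then stands at 44.0 % and isomer B at 13.2 %, so the added target is 11.1 % and the total for west and south 23.3 %. By this reckoning, north leads by more than the margin.

The forecast names north, with 21.4 % west (19.5 % to 23.5 %), 32.3 % north (30 % to 34.5 %) and 21.4 % south (19.5 % to 23.5 %), holding that “the tank's broad residence-time spread and lower conversion past the target keep more of it at steady state”.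

The simulation gives north, with 21.3 % west, 32.3 % north and 21.3 % south. Starting material's half-life by its step to target alone, 0.53 h, is shorter than the 2.48 h that D gives target, forward steps alone. At the end the south flask holds 50.5 % isomer A, and the north tank's outlet carries 37.9 %. Left for 80.0 h, the south flask reaches a drain number of 22.3 and still holds 7.78 % target.

All constants belong to no real substance; no experiment stands behind them.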